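**Plan**

- Ring A carries C5(OH)–C6(OMe)–C7(OH), a masked 2-methoxy-1,3-dicarbonyl unit bridging C4a and C8 of the pyranone. It is therefore cut at C7–C8 and C5–C6 into methyl methoxyacetate (C6, its OMe, C7) and a 2-methyl-4-pyranone-3-carboxylate (methyl = C8, ester carbon = C5).
- The pyranone is cut at O1–C2 and C4–C4a into methyl acetoacetate (C8, C8a, O1, C4a, C5) and a 3-methoxy-2-arylacryloyl chloride, which comes from 2,3,4-trimethoxyphenylacetic acid and methyl formate (C2).
- Forward order: ring B is bought with the arylacetic acid, ring C is closed next by O1–C2 addition–elimination, and ring A is fused on last by a one-pot lateral Claisen/Dieckmann annulation that aromatises to the free 5,7-diol.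
- Because O1–C8a exists before ring A does, a 6-OMe/8-OMe mix-up is structurally excluded, and no protecting group or demethylation is needed.
- Stereochemistry: the target has no stereocentre and its aryl–C3 axis rotates freely; the E enol ethers on the way are lost when ring C forms.

Key step: step 7

Remark: outside systematic names, atoms are numbered as in the isoflavone (O1, C2, C3, C4, C4a, C5 to C8, C8a), also in precursors; compounds 1, 3, 8 and 11 are taken to be commercial.

**Route**

Step 1
Reactants: 1 2,3,4-trimethoxyphenylacetic acid
Product: 2 methyl 2-(2,3,4-trimethoxyphenyl)acetate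
Conditions: MeOH, H2SO4 (cat.), reflux
Reagents that add atoms: methanol, CO
Why: Fischer esterification of an unhindered arylacetic acid in excess methanol should go to completion, and the aryl methyl ethers are inert to catalytic acid.

Step 2
Reactants: 2 methyl 2-(2,3,4-trimethoxyphenyl)acetate; 3 methyl formate
Product: 5 methyl (E)-3-methoxy-2-(2,3,4-trimethoxyphenyl)acrylate, via sodium enolate 4 (not isolated)
Conditions: NaH, THF–DMF, 0 °C to rt; then Me2SO4, 0 °C to rt
Reagents that add atoms: dimethyl sulfate, COS(=O)(=O)OC
Why: Crossed Claisen formylation of the ester enolate by the non-enolisable formate gives the stabilised sodium enolate 4, which a hard methylating agent in a dipolar aprotic medium alkylates on oxygen, the standard entry to β-methoxyacrylates; the expected E geometry has no consequence later.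

Step 3
Reactants: 5 methyl (E)-3-methoxy-2-(2,3,4-trimethoxyphenyl)acrylate
Product: 6 (E)-3-methoxy-2-(2,3,4-trimethoxyphenyl)acrylic acid
Conditions: NaOH, MeOH–H2O, 50 °C; then 1 M HCl, 0 °C, to pH 3
Reagents that add atoms: sodium hydroxide, [Na+].[OH-]
Why: Saponification (acyl–oxygen cleavage by hydroxide) of this vinylogous carbonate should be slow but clean in aqueous methanol, where addition–elimination at the β-carbon by methoxide is degenerate and the carboxylate formed is no longer an acceptor; brief cold acidification spares the enol ether.

Step 4
Reactants: 6 (E)-3-methoxy-2-(2,3,4-trimethoxyphenyl)acrylic acid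
Product: 7 (E)-3-methoxy-2-(2,3,4-trimethoxyphenyl)acryloyl chloride
Conditions: (COCl)2, DMF (cat.), CH2Cl2, 0 °C to rt; concentrate, use crude
Reagents that add atoms: oxalyl chloride, O=C(Cl)C(=O)Cl
Why: Vilsmeier-type activation by catalytic DMF converts the acid into its chloride with only gaseous by-products, as is routine for β-alkoxyacryloyl chlorides, and the absence of an α-hydrogen rules out ketene formation.

Step 5
Reactants: 7 (E)-3-methoxy-2-(2,3,4-trimethoxyphenyl)acryloyl chloride; 8 methyl acetoacetate
Product: 9 methyl (2E,4E)-2-(1-hydroxyethylidene)-5-methoxy-3-oxo-4-(2,3,4-trimethoxyphenyl)pent-4-enoate (C-acylated tricarbonyl, drawn as the enol chelated to the new ketone)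
Conditions: MgCl2 (1 equiv), pyridine (2 equiv), CH2Cl2, 0 °C to rt; cold dilute HCl work-up
Reagents that add atoms: none
Why: Soft enolisation of the β-keto ester as its magnesium chelate with an amine base gives C-acylation by acid chlorides (Claisen-type acylation of an active methylene compound), because the chelate ties up both oxygens and leaves carbon as the nucleophilic site.

Step 6
Reactants: 9 methyl (2E,4E)-2-(1-hydroxyethylidene)-5-methoxy-3-oxo-4-(2,3,4-trimethoxyphenyl)pent-4-enoate
Product: 10 methyl 2-methyl-4-oxo-5-(2,3,4-trimethoxyphenyl)-4H-pyran-3-carboxylate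
Conditions: CF3CO2H (cat.), CH2Cl2, rt
Reagents that add atoms: none
Why: Acid-catalysed intramolecular oxa-Michael addition of the acetyl enol oxygen to the β-methoxy enone (6-endo-trig, O1–C2 bond) followed by loss of methanol is the established closure of β-methoxyacryloyl-acylated carbonyl compounds to 4-pyranones; it is driven by the aromatic character of the pyranone and erases the enol ether geometry.

Step 7
Reactants: 10 methyl 2-methyl-4-oxo-5-(2,3,4-trimethoxyphenyl)-4H-pyran-3-carboxylate; 11 methyl methoxyacetate
Product: 14 5,7-dihydroxy-6-methoxy-3-(2,3,4-trimethoxyphenyl)-4H-chromen-4-one (target), via side-chain ketone 12 (not isolated), via dilithium bis-phenoxide 13 (not isolated)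
Conditions: LiN(iPr)2 (1.1 equiv), THF, −78 °C; 11, −78 to −30 °C; LiN(iPr)2 (2.5 equiv), −78 to 0 °C; then cold 1 M HCl
Reagents that add atoms: none
Why: Proposed new method: the methyl group of 10 (future C8) is a vinylogous α-position of both the ring ketone and the adjacent ester, so LiN(iPr)2 should give an extended dienolate whose γ-carbon attacks the ester carbonyl of 11 (lateral Claisen, C7–C8 bond) to give 12 as its stabilised enolate, after which more base removes a proton from the methoxy-bearing carbon and this more reactive dianion terminus attacks the adjacent ring ester (Dieckmann, C5–C6 bond), methoxide leaves and the dione tautomerises to bis-phenoxide 13, which the acidic quench converts into 14. The closest known reaction type is the Claisen–Dieckmann benzannulation of ortho-toluate lateral anions with esters to 1,3-dihydroxyarenes (a relative of the Staunton–Weinreb annulation and of biomimetic polyketide aromatisation), together with the known lateral acylation of 2-methyl-4-pyranones; fusing a benzene ring onto a monocyclic 2-methyl-4-pyranone-3-carboxylate in this way is the untested extension. Ring A (C4a, C5, C6, C7, C8, C8a) closes in a 6-(enolendo)-exo-trig mode, the C6=C7 enolate bond lying inside the new ring and the ester C=O outside it. No stereocentre is formed. The step needs γ-carbon rather than α-carbon or oxygen acylation and carbon rather than oxygen ring closure, and both are secured thermodynamically: the wrong adducts are retro-Claisen or transesterification partners that lithium methoxide reopens, whereas only the C-closed ring drains irreversibly into the aromatic bis-phenoxide, while the anionic dienolate shields the pyranone from nucleophilic ring opening. The 6-methoxy versus 8-methoxy regiochemistry is fixed by the substrate, since O1–C8a is already present in 10 and C5 is its ester carbon.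

**Compound list**

1 | 2,3,4-trimethoxyphenylacetic acid | COc1ccc(CC(=O)O)c(OC)c1OC | starting material
2 | methyl 2-(2,3,4-trimethoxyphenyl)acetate | COC(=O)Cc1ccc(OC)c(OC)c1OC | intermediate
3 | methyl formate | COC=O | starting material
4 | sodium 3-methoxy-3-oxo-2-(2,3,4-trimethoxyphenyl)prop-1-en-1-olate (enolate of the α-formyl ester, geometry not defined, not isolated) | [Na+].[O-]C=C(C(=O)OC)c1ccc(OC)c(OC)c1OC | intermediate
5 | methyl (E)-3-methoxy-2-(2,3,4-trimethoxyphenyl)acrylate | CO/C=C(\c1ccc(OC)c(OC)c1OC)C(=O)OC | intermediate
6 | (E)-3-methoxy-2-(2,3,4-trimethoxyphenyl)acrylic acid | CO/C=C(\c1ccc(OC)c(OC)c1OC)C(=O)O | intermediate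
7 | (E)-3-methoxy-2-(2,3,4-trimethoxyphenyl)acryloyl chloride | CO/C=C(\c1ccc(OC)c(OC)c1OC)C(=O)Cl | intermediate
8 | methyl acetoacetate | COC(=O)CC(C)=O | starting material
9 | methyl (2E,4E)-2-(1-hydroxyethylidene)-5-methoxy-3-oxo-4-(2,3,4-trimethoxyphenyl)pent-4-enoate (chelated enol of the C-acylated tricarbonyl) | C/C(O)=C(\C(=O)OC)C(=O)/C(=C/OC)c1ccc(OC)c(OC)c1OC | intermediate
10 | methyl 2-methyl-4-oxo-5-(2,3,4-trimethoxyphenyl)-4H-pyran-3-carboxylate | COC(=O)c1c(C)occ(-c2ccc(OC)c(OC)c2OC)c1=O | intermediate
11 | methyl methoxyacetate | COCC(=O)OC | starting material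
12 | methyl 2-(3-methoxy-2-oxopropyl)-4-oxo-5-(2,3,4-trimethoxyphenyl)-4H-pyran-3-carboxylate (present as its lithium enolate, not isolated) | COCC(=O)Cc1occ(-c2ccc(OC)c(OC)c2OC)c(=O)c1C(=O)OC | intermediate
13 | dilithium 6-methoxy-4-oxo-3-(2,3,4-trimethoxyphenyl)-4H-chromene-5,7-diolate (not isolated) | [Li+].[Li+].COc1ccc(-c2coc3cc([O-])c(OC)c([O-])c3c2=O)c(OC)c1OC | intermediate
14 | 5,7-dihydroxy-6-methoxy-3-(2,3,4-trimethoxyphenyl)-4H-chromen-4-one (CNP0144156.0) | COc1ccc(-c2coc3cc(O)c(OC)c(O)c3c2=O)c(OC)c1OC | target

**Count and risks**

Total step count: 7. Longest linear sequence: 7 steps (1 → 2 → 5 → 6 → 7 → 9 → 10 → 14); 3, 8 and 11 enter as bought partners.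

Steps most likely to fail:

1. Step 7 (carries the label). Several processes may defeat it:
   - proton transfer from the newly formed, more acidic ketone to unreacted dienolate may stall the lateral acylation;
   - the amide base may enolise methyl methoxyacetate, which then self-condenses;
   - methoxide or amide may open the pyranone by conjugate attack at C2;
   - the second deprotonation may not reach the methoxy-bearing carbon, so that ring closure never starts.

   Fallback, known chemistry only, setting out from 1 and coming back at 14: Friedel–Crafts (Houben–Hoesch-type) acylation of commercial 2-methoxybenzene-1,3,5-triol F1 with acid 1 in BF3·OEt2 at about 80 °C should give the deoxybenzoin 1-(2,4,6-trihydroxy-3-methoxyphenyl)-2-(2,3,4-trimethoxyphenyl)ethan-1-one F2. One-carbon insertion and ring closure with DMF, MeSO2Cl and BF3·OEt2 at about 60 °C would then give 14. Because either ortho hydroxyl can close, it may be accompanied by the isomer 5,7-dihydroxy-8-methoxy-3-(2,3,4-trimethoxyphenyl)-4H-chromen-4-one F3. F3 would be converged on 14 by brief treatment with alkali (ring opening at C2 and reclosure, the isoflavone counterpart of the Wessely–Moser rearrangement). The direction of that isomerisation, from the 8-methoxy to the 6-methoxy series, is stated from recollection of the isoflavone literature and should be confirmed. This gives up the built-in regiocontrol of the main route but relies only on established isoflavone chemistry.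

2. Step 5. The enolate may be acylated on oxygen. Pyridine or the enolate may attack the β-carbon of the acryloyl chloride (addition–elimination displacing methoxide) instead of the carbonyl. The hindered, donor-deactivated acid chloride may react sluggishly. The crowded tricarbonyl may lose its acetyl group by retro-Claisen cleavage on work-up.

   Fallback, setting out from 7 and 8 and coming back at 9: 8 is first condensed with pyrrolidine to the enamino ester methyl (E)-3-(pyrrolidin-1-yl)but-2-enoate F4. Stork-type C-acylation of F4 with 7 (Et3N, CH2Cl2) should give the push-pull enaminone methyl 2-[(E)-3-methoxy-2-(2,3,4-trimethoxyphenyl)acryloyl]-3-(pyrrolidin-1-yl)but-2-enoate F5. Aqueous acid then hydrolyses the enamine to 9, which under the same acid would already begin to close to 10. The neutral carbon nucleophile avoids the metal enolate and its O-acylation, and the tertiary amine cannot end up in the ring.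

3. Step 3. Hydroxide may add to the β-carbon so that the enol ether is lost as the formyl acid, which decarboxylates. The enol ether may be hydrolysed during acidification. The vinylogous carbonate ester may resist hydrolysis.

   Fallback, setting out from 1 and coming back at 10 (C2 is brought in only after the acylation, so no β-methoxyacrylic acid or chloride is needed): acid 1 with (COCl)2 and catalytic DMF gives 2-(2,3,4-trimethoxyphenyl)acetyl chloride F6. C-acylation of the magnesium enolate of 8 (MgCl2, pyridine, CH2Cl2) gives methyl 2-acetyl-3-oxo-4-(2,3,4-trimethoxyphenyl)butanoate F7. N,N-dimethylformamide dimethyl acetal in toluene at 80 °C should aminomethylenate the benzylic methylene, and the enol oxygen then displaces dimethylamine to close pyranone 10, as in the deoxybenzoin route to isoflavones. The price is possible competition from the acetyl methyl group and O-methylation of the enol by the acetal.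

**Further compounds**

F1 | step 7 | 2-methoxybenzene-1,3,5-triol | COc1c(O)cc(O)cc1O
F2 | step 7 | 1-(2,4,6-trihydroxy-3-methoxyphenyl)-2-(2,3,4-trimethoxyphenyl)ethan-1-one | COc1ccc(CC(=O)c2c(O)cc(O)c(OC)c2O)c(OC)c1OC
F3 | step 7 | 5,7-dihydroxy-8-methoxy-3-(2,3,4-trimethoxyphenyl)-4H-chromen-4-one | COc1ccc(-c2coc3c(OC)c(O)cc(O)c3c2=O)c(OC)c1OC
F4 | step 5 | methyl (E)-3-(pyrrolidin-1-yl)but-2-enoate | COC(=O)/C=C(\C)N1CCCC1
F5 | step 5 | methyl 2-[(E)-3-methoxy-2-(2,3,4-trimethoxyphenyl)acryloyl]-3-(pyrrolidin-1-yl)but-2-enoate | COC(=O)C(C(=O)/C(=C/OC)c1ccc(OC)c(OC)c1OC)=C(C)N1CCCC1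
F6 | step 3 | 2-(2,3,4-trimethoxyphenyl)acetyl chloride | COc1ccc(CC(=O)Cl)c(OC)c1OC
F7 | step 3 | methyl 2-acetyl-3-oxo-4-(2,3,4-trimethoxyphenyl)butanoate | COC(=O)C(C(C)=O)C(=O)Cc1ccc(OC)c(OC)c1OC
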